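**Retrosynthetic overview**

- The target, 3,5,7,8-tetramethoxy-2-(2-methoxyphenyl)-4H-chromen-4-one, is traced back through O-methylation to the 3-hydroxyflavone, and this to a 2-aryl-3-nitro-2H-chromene in which the nitro group at C3 stands in for the C3 oxygen.
- The plan rests on one feature of ring C (the pyranone): the bonds O1–C2 and C3–C4 lie opposite each other. Cutting both leaves the four-atom unit O1–C8a–C4a–C4, already present in a salicylaldehyde (ring A), and the two-atom unit C2–C3, present in a β-nitrostyrene that carries ring B.
- Both bonds are formed in one domino oxa-Michael–Henry condensation. Ring C is the only ring made; rings A and B are bought as arenes.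
- The 5,7,8-trimethoxy pattern of ring A corresponds to 2-hydroxy-3,4,6-trimethoxybenzaldehyde. This comes from 2,3,5-trimethoxyphenol by ortho-formylation, and the phenol from 4,6-dimethoxysalicylaldehyde by benzylation, Baeyer–Villiger oxidation, methylation and hydrogenolysis.
- The ring B partner, (E)-2-methoxy-β-nitrostyrene, comes from Henry condensation of 2-methoxybenzaldehyde with nitromethane.

Key step: step 7

Remark on the chemistry: the target has no stereocentre. The C2 centre of the chroman and chromene intermediates, and the further centres of the transient chromans, are not controlled; these compounds are carried as racemates or diastereomer mixtures and are written without stereodescriptors, since all of them converge on the achiral flavonol.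

**Route**

Step 1
Reactants: 1 4,6-dimethoxysalicylaldehyde (2-hydroxy-4,6-dimethoxybenzaldehyde)
Product: 2 2-(benzyloxy)-4,6-dimethoxybenzaldehyde
Conditions: BnBr, K2CO3, DMF, 60 °C
Reagents that add atoms: benzyl bromide, BrCc1ccccc1
Why: Williamson ether synthesis on the acidic ortho-hydroxyl masks the oxygen that must become O1 as a benzyl ether, so that it stays distinguishable from the oxygen introduced next.

Step 2
Reactants: 2 2-(benzyloxy)-4,6-dimethoxybenzaldehyde
Product: 4 2-(benzyloxy)-4,6-dimethoxyphenol, via aryl formate 3 (not isolated)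
Conditions: mCPBA, CH2Cl2, 0 °C to rt; then K2CO3 (cat.), MeOH, N2, rt
Reagents that add atoms: 3-chloroperoxybenzoic acid (mCPBA), OOC(=O)c1cccc(Cl)c1
Why: Baeyer–Villiger (Dakin-type) oxidation, in which the trialkoxyaryl group with its ortho and para donors migrates in preference to hydride to give aryl formate 3, which methanolysis cleaves to the phenol without touching the benzyl ether.

Step 3
Reactants: 4 2-(benzyloxy)-4,6-dimethoxyphenol
Product: 5 1-(benzyloxy)-2,3,5-trimethoxybenzene
Conditions: MeI, K2CO3, acetone, reflux
Reagents that add atoms: iodomethane, CI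
Why: Williamson O-methylation of the only free phenol fixes the future C8 methoxy group.

Step 4
Reactants: 5 1-(benzyloxy)-2,3,5-trimethoxybenzene
Product: 6 2,3,5-trimethoxyphenol
Conditions: H2 (1 atm), Pd/C, EtOAc/MeOH, rt
Reagents that add atoms: none
Why: Catalytic hydrogenolysis cleaves only the benzylic C–O bond, the aryl methyl ethers and the arene being inert under these conditions, and frees the phenol that will become O1.

Step 5
Reactants: 6 2,3,5-trimethoxyphenol
Product: 8 2-hydroxy-3,4,6-trimethoxybenzaldehyde, via salicyl alcohol 7 (not isolated)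
Conditions: MgCl2, Et3N, (CH2O)n, MeCN, reflux; then 1 M HCl
Reagents that add atoms: paraformaldehyde (as formaldehyde), C=O
Why: Magnesium-mediated ortho-formylation of a phenol (Casnati–Skattebøl reaction) delivers formaldehyde inside the magnesium phenoxide chelate to the only free ortho carbon, C6, and salicyl alcohol 7 is oxidised in the flask by hydride transfer to a second formaldehyde.

Step 6
Reactants: 9 2-methoxybenzaldehyde; 10 nitromethane
Product: 11 (E)-1-methoxy-2-(2-nitrovinyl)benzene
Conditions: MeNO2 (excess), NH4OAc, AcOH, 100 °C
Reagents that add atoms: none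
Why: Henry (nitroaldol) condensation with loss of water gives the conjugated nitroalkene, for which the (E) isomer is the thermodynamic product.

Step 7
Reactants: 8 2-hydroxy-3,4,6-trimethoxybenzaldehyde; 11 (E)-1-methoxy-2-(2-nitrovinyl)benzene
Product: 14 5,7,8-trimethoxy-2-(2-methoxyphenyl)-3-nitro-2H-chromene (racemic), via oxa-Michael adduct 12 (not isolated), via nitrochromanol 13 (not isolated)
Conditions: DABCO (0.5 equiv), 11 (1.5 equiv), MeCN (minimal), 60 °C
Reagents that add atoms: none
Why: DABCO generates the phenoxide of 8, which adds to the β-carbon of nitroalkene 11 to form O1–C2 and the nitronate of 12; the nitronate carbon then attacks the ortho aldehyde in an intramolecular Henry reaction to form C3–C4, and E1cB loss of water from nitro alcohol 13 gives the conjugated nitroalkene 14. The closest known reaction type is the tertiary-amine-catalysed domino oxa-Michael–Henry condensation of salicylaldehydes with β-nitrostyrenes to 2-aryl-3-nitro-2H-chromenes. Ring C closes in a 6-exo-trig (enolexo) mode, the nitronate carbon attacking the aldehyde carbonyl. The one new stereocentre, C2, is formed without any controlling element and is racemic, which is of no consequence because it becomes sp2 in step 8. The step needs conjugate addition to precede carbonyl addition and offers no regiochemical choice, since the single phenol sits ortho to the aldehyde; the irreversible dehydration should pull the reversible oxa-Michael and Henry equilibria forward, although the donor-rich aldehyde flanked by the 6-methoxy group will slow the closure.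

Step 8
Reactants: 14 5,7,8-trimethoxy-2-(2-methoxyphenyl)-3-nitro-2H-chromene
Product: 17 3-hydroxy-5,7,8-trimethoxy-2-(2-methoxyphenyl)-4H-chromen-4-one, via nitro epoxide 15 (not isolated), via dihydroflavonol 16 (not isolated)
Conditions: 30% aq H2O2, 2 M NaOH, MeOH/THF, 0 °C to rt; then AcOH to pH 5
Reagents that add atoms: hydrogen peroxide, OO; sodium hydroxide, [Na+].[OH-]
Why: This is the known alkaline-peroxide conversion of 2-aryl-3-nitro-2H-chromenes into flavonols, in which Weitz–Scheffer nucleophilic epoxidation gives nitro epoxide 15, hydroxide opens it at benzylic C4 with expulsion of nitrite from C3, the resulting ketol enolises to dihydroflavonol 16, and excess alkaline peroxide dehydrogenates this to the flavonol, erasing the C2 stereocentre.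

Step 9
Reactants: 17 3-hydroxy-5,7,8-trimethoxy-2-(2-methoxyphenyl)-4H-chromen-4-one
Product: 18 3,5,7,8-tetramethoxy-2-(2-methoxyphenyl)-4H-chromen-4-one
Conditions: MeI, K2CO3, acetone, reflux
Reagents that add atoms: iodomethane, CI
Why: Williamson O-methylation of the acidic enolic 3-hydroxyl, the only free OH group, completes the target.

**Compound list**

1 | 4,6-dimethoxysalicylaldehyde (2-hydroxy-4,6-dimethoxybenzaldehyde) | COc1cc(O)c(C=O)c(OC)c1 | starting material
2 | 2-(benzyloxy)-4,6-dimethoxybenzaldehyde | COc1cc(OCc2ccccc2)c(C=O)c(OC)c1 | intermediate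
3 | 2-(benzyloxy)-4,6-dimethoxyphenyl formate | COc1cc(OCc2ccccc2)c(OC=O)c(OC)c1 | intermediate
4 | 2-(benzyloxy)-4,6-dimethoxyphenol | COc1cc(OCc2ccccc2)c(O)c(OC)c1 | intermediate
5 | 1-(benzyloxy)-2,3,5-trimethoxybenzene | COc1cc(OCc2ccccc2)c(OC)c(OC)c1 | intermediate
6 | 2,3,5-trimethoxyphenol | COc1cc(O)c(OC)c(OC)c1 | intermediate
7 | 2-(hydroxymethyl)-3,5,6-trimethoxyphenol | OCc1c(O)c(OC)c(OC)cc1OC | intermediate
8 | 2-hydroxy-3,4,6-trimethoxybenzaldehyde | O=Cc1c(O)c(OC)c(OC)cc1OC | intermediate
9 | 2-methoxybenzaldehyde | COc1ccccc1C=O | starting material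
10 | nitromethane | C[N+](=O)[O-] | starting material
11 | (E)-1-methoxy-2-(2-nitrovinyl)benzene | COc1ccccc1/C=C/[N+](=O)[O-] | intermediate
12 | 3,4,6-trimethoxy-2-[1-(2-methoxyphenyl)-2-nitroethoxy]benzaldehyde (racemic) | COc1ccccc1C(C[N+](=O)[O-])Oc1c(OC)c(OC)cc(OC)c1C=O | intermediate
13 | 5,7,8-trimethoxy-2-(2-methoxyphenyl)-3-nitrochroman-4-ol (racemic, diastereomer mixture) | COc1ccccc1C1Oc2c(OC)c(OC)cc(OC)c2C(O)C1[N+](=O)[O-] | intermediate
14 | 5,7,8-trimethoxy-2-(2-methoxyphenyl)-3-nitro-2H-chromene (racemic) | COc1ccccc1C1Oc2c(OC)c(OC)cc(OC)c2C=C1[N+](=O)[O-] | intermediate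
15 | 3,4-epoxy-5,7,8-trimethoxy-2-(2-methoxyphenyl)-3-nitrochroman (racemic, relative configuration not controlled) | COc1ccccc1C1Oc2c(OC)c(OC)cc(OC)c2C2OC12[N+](=O)[O-] | intermediate
16 | 3-hydroxy-5,7,8-trimethoxy-2-(2-methoxyphenyl)chroman-4-one (racemic, relative configuration not controlled) | COc1ccccc1C1Oc2c(OC)c(OC)cc(OC)c2C(=O)C1O | intermediate
17 | 3-hydroxy-5,7,8-trimethoxy-2-(2-methoxyphenyl)-4H-chromen-4-one | COc1ccccc1-c1oc2c(OC)c(OC)cc(OC)c2c(=O)c1O | intermediate
18 | 3,5,7,8-tetramethoxy-2-(2-methoxyphenyl)-4H-chromen-4-one | COc1ccccc1-c1oc2c(OC)c(OC)cc(OC)c2c(=O)c1OC | target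

**Step count**

Total steps: 9. Longest linear sequence: 8 steps (steps 1 to 5, then 7, 8 and 9, from compound 1); step 6 is a one-step branch.

**Steps most likely to fail**

Step 7. The Henry closure onto an aldehyde carbon that is deactivated by three methoxy donors and flanked by the 6-methoxy group may be too slow. Reversal of the oxa-Michael addition and amine-initiated oligomerisation of the nitroalkene would then consume the material. The fallback sets out from 8 and 11 and returns to the route at 14; it replaces the aldehyde by a stronger electrophile. Condensation of 8 with 4-methylbenzenesulfonamide (Si(OEt)4, 160 °C) should give the N-tosylimine N-(2-hydroxy-3,4,6-trimethoxybenzylidene)-4-methylbenzenesulfonamide F1. A DABCO-mediated domino oxa-Michael–aza-Henry reaction of this imine with 11 should give N-[5,7,8-trimethoxy-2-(2-methoxyphenyl)-3-nitrochroman-4-yl]-4-methylbenzenesulfonamide F2 as a racemate. DBU in toluene at 80 °C should then eliminate the sulfonamide by an E1cB pathway through the nitronate and give 14.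

Step 8. Oxidative ring fission of the electron-rich flavonol and of its enediol precursors in alkaline peroxide may compete, or the sequence may stop after epoxidation without clean loss of nitrite. The fallback sets out from 6 and returns to the route at 18; it brings in the C3 oxygen as a methoxyacetyl unit and closes ring C by the Baker–Venkataraman sequence. BF3·OEt2-mediated ortho-acylation of 6 with methoxyacetic acid (90 °C) should give 1-(2-hydroxy-3,4,6-trimethoxyphenyl)-2-methoxyethan-1-one F3; the chelated ortho-hydroxy ketone is the thermodynamic product, and the para position lies between two methoxy groups. O-Acylation with 2-methoxybenzoyl chloride in pyridine should give 2-(methoxyacetyl)-3,5,6-trimethoxyphenyl 2-methoxybenzoate F4. The acyl shift with KOH in pyridine at 50 °C should give 1-(2-hydroxy-3,4,6-trimethoxyphenyl)-2-methoxy-3-(2-methoxyphenyl)propane-1,3-dione F5. Cyclodehydration with H2SO4 in AcOH at 100 °C should give 18 directly.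

Step 5. Formylation may stop short, or the electron-rich ring may condense further with formaldehyde to diarylmethanes before the hydride transfer that raises the hydroxymethyl stage to the aldehyde. The fallback sets out from 6 and returns to the route at 8; it introduces and oxidises the carbon in separate stages. Boron-templated ortho-hydroxymethylation of 6 (PhB(OH)2, paraformaldehyde, catalytic propionic acid, toluene, reflux with water removal) should give 5,7,8-trimethoxy-2-phenyl-4H-1,3,2-benzodioxaborinine F6. Transesterification with propane-1,3-diol should release salicyl alcohol 7, here isolated, and MnO2 in CH2Cl2 should oxidise its benzylic alcohol to 8.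

**Further compounds**

F1 | step 7 | N-(2-hydroxy-3,4,6-trimethoxybenzylidene)-4-methylbenzenesulfonamide | Cc1ccc(cc1)S(=O)(=O)/N=C/c1c(O)c(OC)c(OC)cc1OC
F2 | step 7 | N-[5,7,8-trimethoxy-2-(2-methoxyphenyl)-3-nitrochroman-4-yl]-4-methylbenzenesulfonamide (racemic) | COc1ccccc1C1Oc2c(OC)c(OC)cc(OC)c2C(NS(=O)(=O)c2ccc(C)cc2)C1[N+](=O)[O-]
F3 | step 8 | 1-(2-hydroxy-3,4,6-trimethoxyphenyl)-2-methoxyethan-1-one | COCC(=O)c1c(O)c(OC)c(OC)cc1OC
F4 | step 8 | 2-(methoxyacetyl)-3,5,6-trimethoxyphenyl 2-methoxybenzoate | COCC(=O)c1c(OC(=O)c2ccccc2OC)c(OC)c(OC)cc1OC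
F5 | step 8 | 1-(2-hydroxy-3,4,6-trimethoxyphenyl)-2-methoxy-3-(2-methoxyphenyl)propane-1,3-dione | COc1ccccc1C(=O)C(OC)C(=O)c1c(O)c(OC)c(OC)cc1OC
F6 | step 5 | 5,7,8-trimethoxy-2-phenyl-4H-1,3,2-benzodioxaborinine | COc1cc(OC)c2c(c1OC)OB(c1ccccc1)OC2
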